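**Retrosynthetic overview**
- The target is an achiral bis(indol-3-yl)methane. Cut one indole C3–CH2 bond to give N-tert-prenylindole (C3 nucleophile) and the methiodide of 1-tert-prenylgramine (latent 3-methyleneindoleninium electrophile); the bond is made by a Mannich/Michael-type addition.
- The gramine comes from the same N-tert-prenylindole and dimethylmethyleneiminium iodide (Mannich reaction), so both halves derive from one common indole.
- N-tert-Prenylindole ⇒ N-tert-prenylindoline ⇒ N-(1,1-dimethylpropargyl)indoline ⇒ indoline + 3-chloro-3-methylbut-1-yne.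
- Ring order: no ring is built. The bicyclic core is bought as indoline, aromatised to the indole after N-alkylation, and the two indoles are then joined through the CH2 carbon.

Assumption: the target has no stereocentre or other stereogenic element, so "single enantiomer" is taken to mean the single achiral structure drawn and no stereocontrol is needed.

**Step 1**
Reactants: 1 indoline (2,3-dihydro-1H-indole); 2 3-chloro-3-methylbut-1-yne
Product: 3 1-(2-methylbut-3-yn-2-yl)indoline
Conditions: CuCl (10 mol %), Et3N (1.5 equiv), THF, 0 °C → rt
Reagents that add atoms: none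
Why: Copper-catalysed propargylic amination (Hennion–Nicholas type, via a copper acetylide/allenylidene) lets the secondary aryl amine attack the tertiary propargylic carbon to give the hindered N–C(CH3)2 bond; no stereocentre is formed.

**Step 2**
Reactants: 3 1-(2-methylbut-3-yn-2-yl)indoline
Product: 4 1-(2-methylbut-3-en-2-yl)indoline
Conditions: H2 (1 atm), Pd/CaCO3–Pb(OAc)2 (Lindlar catalyst), quinoline, EtOAc, rt, stopped after 1 equiv H2
Reagents that add atoms: none
Why: Lindlar semihydrogenation stops the terminal alkyne at the terminal vinyl group because the poisoned catalyst reduces the hindered monosubstituted alkene only slowly; no stereocentre is formed.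

**Step 3**
Reactants: 4 1-(2-methylbut-3-en-2-yl)indoline
Product: 5 1-(2-methylbut-3-en-2-yl)-1H-indole
Conditions: activated MnO2 (10 equiv), CH2Cl2, rt
Reagents that add atoms: none
Why: Dehydrogenation of the indoline to the indole is driven by aromatisation, and MnO2 leaves the isolated vinyl group untouched; no stereocentre is involved.

**Step 4**
Reactants: 5 1-(2-methylbut-3-en-2-yl)-1H-indole
Product: 6 N,N-dimethyl-1-[1-(2-methylbut-3-en-2-yl)-1H-indol-3-yl]methanamine (1-tert-prenylgramine)
Conditions: [CH2=NMe2]I (1.2 equiv), MeCN, rt; then 1 M aq NaOH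
Reagents that add atoms: N,N-dimethylmethyleneiminium iodide (Eschenmoser's salt), C=[N+](C)C.[I-]
Why: Intermolecular Mannich reaction of the preformed iminium ion at the nucleophilic indole C3 under non-acidic conditions that spare the acid-labile N-tert-prenyl group; the new carbon is a CH2, so no stereocentre is formed.

**Step 5**
Reactants: 6 N,N-dimethyl-1-[1-(2-methylbut-3-en-2-yl)-1H-indol-3-yl]methanamine
Product: 7 N,N,N-trimethyl-1-[1-(2-methylbut-3-en-2-yl)-1H-indol-3-yl]methanaminium iodide
Conditions: MeI (5 equiv), THF, 0 °C → rt; precipitate filtered and used at once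
Reagents that add atoms: iodomethane, CI
Why: Menshutkin quaternisation turns the dimethylamino group into a trimethylammonium leaving group, and excess MeI with precipitation of the salt suppresses transalkylation; no stereocentre is formed.

**Step 6**
Reactants: 7 N,N,N-trimethyl-1-[1-(2-methylbut-3-en-2-yl)-1H-indol-3-yl]methanaminium iodide; 5 1-(2-methylbut-3-en-2-yl)-1H-indole
Product: 9 polonidine A [bis(1-(2-methylbut-3-en-2-yl)-1H-indol-3-yl)methane], via 3-methyleneindoleninium iodide 8 (not isolated)
Conditions: 5 (1.5 equiv), NaHCO3 (2 equiv), MeCN, 80 °C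
Reagents that add atoms: none
Why: Heating ionises 7 by retro-Mannich-type loss of Me3N to the vinylogous iminium ion 8, whose exocyclic CH2 is attacked by C3 of 5 in an intermolecular Mannich-type (Michael) addition, and rearomatisation gives the achiral product, so no stereocentre arises.

**Compound list**
1 | indoline (2,3-dihydro-1H-indole) | C1Cc2ccccc2N1 | starting material
2 | 3-chloro-3-methylbut-1-yne | C#CC(C)(C)Cl | starting material
3 | 1-(2-methylbut-3-yn-2-yl)indoline | C#CC(C)(C)N1CCc2ccccc21 | intermediate
4 | 1-(2-methylbut-3-en-2-yl)indoline | C=CC(C)(C)N1CCc2ccccc21 | intermediate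
5 | 1-(2-methylbut-3-en-2-yl)-1H-indole | C=CC(C)(C)n1ccc2ccccc21 | intermediate
6 | N,N-dimethyl-1-[1-(2-methylbut-3-en-2-yl)-1H-indol-3-yl]methanamine | C=CC(C)(C)n1cc(CN(C)C)c2ccccc21 | intermediate
7 | N,N,N-trimethyl-1-[1-(2-methylbut-3-en-2-yl)-1H-indol-3-yl]methanaminium iodide | C=CC(C)(C)n1cc(C[N+](C)(C)C)c2ccccc21.[I-] | intermediate
8 | 3-methylidene-1-(2-methylbut-3-en-2-yl)-3H-indol-1-ium iodide (not isolated) | C=CC(C)(C)[N+]1=CC(=C)c2ccccc21.[I-] | intermediate
9 | polonidine A, bis[1-(2-methylbut-3-en-2-yl)-1H-indol-3-yl]methane (achiral) | C=CC(C)(C)n1cc(Cc2cn(C(C)(C)C=C)c3ccccc23)c2ccccc21 | target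

**Totals**
Total step count: 6. Longest linear sequence: 6 steps (1 → 3 → 4 → 5 → 6 → 7 → 9; compound 5 is used a second time in step 6).

**Three steps most likely to fail, with fallbacks**

Step 6 (coupling of 7 with 5). Ionisation of the N-alkyl ammonium salt may be sluggish, or the cation may over-alkylate the product. The fallback sets out from 5 and comes back at 9. Compound 5 (2 equiv) is stirred with 37 % aqueous formaldehyde (1 equiv) and Sc(OTf)3 (5 mol %) in EtOH–H2O at rt. Friedel–Crafts hydroxymethylation at C3 gives [1-(2-methylbut-3-en-2-yl)-1H-indol-3-yl]methanol F1, which is not isolated. Under the Lewis acid it ionises, and the cation is captured by a second molecule of 5 to give 9 directly, replacing steps 4 to 6.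

Step 5 (quaternisation of 6). N-Alkylgramine methiodides can transalkylate unquaternised gramine or decompose on isolation. The fallback sets out from 6 and comes back at 9. Compound 6 is heated with Ac2O (3 equiv) in toluene at 80 °C; acylative C–N cleavage through the N-acetylammonium ion gives [1-(2-methylbut-3-en-2-yl)-1H-indol-3-yl]methyl acetate F2. F2 then alkylates 5 (1.5 equiv) with Sc(OTf)3 (5 mol %) in MeCN at 0 °C → rt to give 9, so no ammonium salt is needed.

Step 1 (copper-catalysed propargylation). Allenyl by-products, cyclisation or low conversion with the tertiary chloride are possible. The fallback sets out from 1 and comes back at 4, skipping 3 and step 2. 2-Methylbut-3-en-2-ol is converted (n-BuLi, Boc2O, THF) into tert-butyl (2-methylbut-3-en-2-yl) carbonate F3. Compounds 1 and F3 with [Pd(C3H5)Cl]2 (2.5 mol %) and Xantphos in THF at rt undergo decarboxylative Tsuji–Trost allylic amination. Under kinetic control the nitrogen attacks the more substituted terminus of the 1,1-dimethylallyl palladium intermediate, giving 4 with the vinyl group already in place.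

**Further compounds**
F1 | step 6 | [1-(2-methylbut-3-en-2-yl)-1H-indol-3-yl]methanol | C=CC(C)(C)n1cc(CO)c2ccccc21
F2 | step 5 | [1-(2-methylbut-3-en-2-yl)-1H-indol-3-yl]methyl acetate | C=CC(C)(C)n1cc(COC(C)=O)c2ccccc21
F3 | step 1 | tert-butyl (2-methylbut-3-en-2-yl) carbonate | C=CC(C)(C)OC(=O)OC(C)(C)C
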